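**Plan**
Feature: piperidine carbons C3, C4, C5 and C6 are the four carbons of a 2,5-disubstituted furan (C3 = furan C2, which carries the C2 aminoethyl carbon; C6 = furan C5, which carries the chain). Oxidative unfolding gives the C3 ketone and closes N1–C6 as a six-membered N,O-hemiaminal.
Retrosynthetic cuts: N1–C6 (imine, then hemiaminal), the C3/C6 oxygens back into the furan (aza-Achmatowicz transform), furan C5–C1' (B-alkyl Suzuki–Miyaura), C3'–C4' (allylboration), C13'–C14' (epoxide opening).
Forward: the C1'–C16' chain is built and joined to a 5-bromofuran that already carries the C2 carbamate. The furan is oxidised to the piperidinone hemiaminal, the enedione level is lowered with zinc, C3 is reduced, and the ring is re-closed through the same N1–C6 bond at the amine level in the last hydrogenation.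
Stereochemistry: C15' from (S)-propylene oxide; C4' from reagent-controlled allylboration; C2 from the tert-butanesulfinamide auxiliary; C3 from chelation-controlled reduction anti to the C2 nitrogen; C6 from hydrogenation of the cyclic imine, cis to the C2 methyl (all-equatorial ring).

Key step: step 9

Remark: hydride delivery to the N-acyliminium ion of the hemiaminal is expected to enter syn to the pseudoaxial C2 methyl group and give the 2,6-trans ring, so C6 is returned to the ketone level and reduced only after the carbamate has been removed.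

Step 1
Reactants: 1 11-bromo-1-undecene; 2 (S)-propylene oxide
Product: 4 (2S)-tetradec-13-en-2-ol, via undec-10-enylmagnesium bromide 3 (not isolated)
Conditions: Mg, THF, rt; then CuI (10 mol %), 2, −30 → 0 °C; aq. work-up
Reagents that add atoms: none
Why: Copper-catalysed Grignard opening of a terminal epoxide takes place at the unsubstituted carbon, so the stereocentre of (S)-propylene oxide becomes C15' without being touched.

Step 2
Reactants: 4
Product: 5 benzyl (2S)-tetradec-13-en-2-yl ether
Conditions: NaH, BnBr, Bu4NI (cat.), THF, 0 °C → rt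
Reagents that add atoms: benzyl bromide, BrCc1ccccc1
Why: Williamson etherification of the sodium alkoxide gives a benzyl ether that should survive every later step up to the final hydrogenolysis.

Step 3
Reactants: 5
Product: 6 (12S)-12-(benzyloxy)tridecanal
Conditions: O3, CH2Cl2, −78 °C; then PPh3, −78 °C → rt
Reagents that add atoms: ozone, [O-][O+]=O
Why: Ozonolysis with reductive work-up cleaves the terminal alkene to the aldehyde whose carbonyl carbon becomes C4', and the benzyl ether is not attacked when the ozone stream is stopped at the end point.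

Step 4
Reactants: 6; 7 B-allyldiisopinocampheylborane prepared from (−)-α-pinene
Product: 8 (4S,15S)-15-(benzyloxy)hexadec-1-en-4-ol
Conditions: Et2O, −78 °C; then aq. NaOH, H2O2, 0 °C → rt
Reagents that add atoms: none
Why: Brown allylboration through a closed chair transition state, in which the isopinocampheyl groups derived from (−)-α-pinene send the allyl group to the Re face of the unbranched aldehyde, should set C4' as S under reagent control, the remote C15' centre having no influence.

Step 5
Reactants: 8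
Product: 9 (4S,15S)-4,15-bis(benzyloxy)hexadec-1-ene
Conditions: NaH, BnBr, Bu4NI (cat.), THF/DMF, 0 °C → rt
Reagents that add atoms: benzyl bromide, BrCc1ccccc1
Why: Williamson etherification of the homoallylic alkoxide, with no stereocentre involved.

Step 6
Reactants: 10 1-(5-bromofuran-2-yl)ethanone; 11 (R)-tert-butanesulfinamide
Product: 13 (R)-N-[(1R)-1-(5-bromofuran-2-yl)ethyl]-2-methylpropane-2-sulfinamide, via N-sulfinyl ketimine 12 (not isolated)
Conditions: Ti(OEt)4, THF, 65 °C; then NaBH4, −48 °C → rt
Reagents that add atoms: none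
Why: One-pot tert-butanesulfinamide condensation and reduction, in which Ti(OEt)4 drives formation of the (E)-ketimine and NaBH4 delivers hydride through the cyclic transition state with boron bound to the sulfinyl oxygen, should give the (RS,R) diastereomer and so set C2, the minor diastereomer being removable by chromatography at this small-fragment stage.

Step 7
Reactants: 13
Product: 15 benzyl N-[(1R)-1-(5-bromofuran-2-yl)ethyl]carbamate, via amine hydrochloride 14 (not isolated)
Conditions: HCl (4 M in dioxane), MeOH, 0 °C; evaporate; then benzyl chloroformate, aq. NaHCO3, EtOAc, 0 °C → rt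
Reagents that add atoms: benzyl chloroformate, O=C(Cl)OCc1ccccc1
Why: Acidic methanolysis cleaves the N–S bond without touching the C–N stereocentre, and Schotten–Baumann acylation installs the carbamate that later acts as the nitrogen nucleophile and is removable by hydrogenolysis.

Step 8
Reactants: 9; 15
Product: 17 benzyl N-[(1R)-1-{5-[(4S,15S)-4,15-bis(benzyloxy)hexadecyl]furan-2-yl}ethyl]carbamate, via alkyl-9-BBN borane 16 (not isolated)
Conditions: 9-BBN, THF, rt; then 15, PdCl2(dppf) (5 mol %), aq. K3PO4, DMF, 50 °C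
Reagents that add atoms: none
Why: Anti-Markovnikov hydroboration of the terminal alkene followed by B-alkyl Suzuki–Miyaura coupling with the heteroaryl bromide forms the furan C5–C1' bond, and carbamate N–H, benzyl ethers and all three stereocentres are inert to these conditions.

Step 9
Reactants: 17
Product: 19 benzyl (2R)-6-[(4S,15S)-4,15-bis(benzyloxy)hexadecyl]-6-hydroxy-2-methyl-3-oxo-3,6-dihydropyridine-1(2H)-carboxylate (both C6 epimers), via cis-enedione 18 (not isolated)
Conditions: mCPBA (1.2 equiv), CH2Cl2, 0 °C → rt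
Reagents that add atoms: mCPBA (3-chloroperoxybenzoic acid), OOC(=O)c1cccc(Cl)c1
Why: The peracid epoxidises the electron-rich 2,5-dialkylfuran and the epoxide collapses to the cis-ene-1,4-dione 18, whose two carbonyl carbons are C3 and C6. The carbamate N–H, held next to the C6 ketone by the Z double bond, adds to it and so forms the N1–C6 bond and the six-membered 6-hydroxy-2H-pyridin-3(6H)-one. This is the aza-Achmatowicz rearrangement of N-acyl furfurylamines. The ring closes by 6-exo-trig addition of nitrogen to the C6 carbonyl. The only new stereocentre, C6, forms without control as a hemiaminal mixture, which is harmless because C6 returns to the carbonyl level in step 10. The step needs chemoselective oxidation of the furan, secured because it is the only electron-rich π system (benzyl ethers and carbamate are inert to peracid at 0 °C), and non-basic conditions, which leave the C2 centre next to the new ketone intact.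

Step 10
Reactants: 19
Product: 20 benzyl N-[(2R,10S,21S)-10,21-bis(benzyloxy)-3,6-dioxodocosan-2-yl]carbamate
Conditions: Zn dust, AcOH, THF, 0 °C → rt; aq. work-up
Reagents that add atoms: none
Why: Zinc in acetic acid reduces the ene-1,4-dione, with which the hemiaminal is in ring–chain equilibrium under acid, to the saturated 1,4-diketone (dissolving-metal conjugate reduction), so that C6 is held at the carbonyl level while carbamate, benzyl ethers and the C2 centre are left alone.

Step 11
Reactants: 20
Product: 21 benzyl N-[(2R,3S,10S,21S)-10,21-bis(benzyloxy)-3-hydroxy-6-oxodocosan-2-yl]carbamate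
Conditions: LiAlH(OtBu)3, EtOH, −78 °C
Reagents that add atoms: none
Why: Chelation-controlled (cyclic Cram model) hydride reduction of the N-carbamoyl α-amino ketone, which is activated by the neighbouring N–H carbamate while the isolated C6 ketone is not, should give the anti amino alcohol and so set C3 as S, the alkoxide then masking C6 as a five-membered lactol.

Step 12
Reactants: 21
Product: 25 (2R,3S,6S)-6-[(4S,15S)-4,15-dihydroxyhexadecyl]-2-methylpiperidin-3-ol, via amino ketone 22 (not isolated), via cyclic imine 23 (not isolated), via bis-benzyl piperidine 24 (not isolated)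
Conditions: H2 (3 atm), Pd(OH)2 on carbon, MeOH then AcOH, rt; aq. NH3 work-up
Reagents that add atoms: none
Why: Hydrogenolysis of the benzyl carbamate frees the amine, which condenses with the C6 ketone to the cyclic imine, and hydrogen should then add to C6=N so that H6 becomes axial and the chain equatorial, cis to the equatorial C2 methyl (intramolecular reductive amination), while both benzyl ethers are cleaved in the same operation.

**Compound list**
1 | 11-bromo-1-undecene | C=CCCCCCCCCCBr | starting material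
2 | (S)-propylene oxide | C[C@H]1CO1 | starting material
3 | undec-10-enylmagnesium bromide | C=CCCCCCCCCC[Mg]Br | intermediate
4 | (2S)-tetradec-13-en-2-ol | C[C@H](O)CCCCCCCCCCC=C | intermediate
5 | benzyl (2S)-tetradec-13-en-2-yl ether | C[C@H](OCc1ccccc1)CCCCCCCCCCC=C | intermediate
6 | (12S)-12-(benzyloxy)tridecanal | C[C@H](OCc1ccccc1)CCCCCCCCCCC=O | intermediate
7 | B-allyldiisopinocampheylborane, enantiomer prepared from (−)-α-pinene (commercial solution) | C=CCB([C@H]1C[C@H]2C[C@@H]([C@@H]1C)C2(C)C)[C@H]1C[C@H]2C[C@@H]([C@@H]1C)C2(C)C | starting material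
8 | (4S,15S)-15-(benzyloxy)hexadec-1-en-4-ol | C[C@H](OCc1ccccc1)CCCCCCCCCC[C@H](O)CC=C | intermediate
9 | (4S,15S)-4,15-bis(benzyloxy)hexadec-1-ene | C[C@H](OCc1ccccc1)CCCCCCCCCC[C@H](OCc1ccccc1)CC=C | intermediate
10 | 1-(5-bromofuran-2-yl)ethanone | CC(=O)c1ccc(Br)o1 | starting material
11 | (R)-tert-butanesulfinamide | CC(C)(C)[S@](N)=O | starting material
12 | (R,E)-N-[1-(5-bromofuran-2-yl)ethylidene]-2-methylpropane-2-sulfinamide | C/C(=N\[S@](=O)C(C)(C)C)c1ccc(Br)o1 | intermediate
13 | (R)-N-[(1R)-1-(5-bromofuran-2-yl)ethyl]-2-methylpropane-2-sulfinamide | C[C@@H](N[S@](=O)C(C)(C)C)c1ccc(Br)o1 | intermediate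
14 | (1R)-1-(5-bromofuran-2-yl)ethanaminium chloride | C[C@@H]([NH3+])c1ccc(Br)o1.[Cl-] | intermediate
15 | benzyl N-[(1R)-1-(5-bromofuran-2-yl)ethyl]carbamate | C[C@@H](NC(=O)OCc1ccccc1)c1ccc(Br)o1 | intermediate
16 | 9-[(4R,15S)-4,15-bis(benzyloxy)hexadecyl]-9-borabicyclo[3.3.1]nonane (C4' unchanged in space; the descriptor is R only because boron ranks below carbon) | C[C@H](OCc1ccccc1)CCCCCCCCCC[C@H](OCc1ccccc1)CCCB1C2CCCC1CCC2 | intermediate
17 | benzyl N-[(1R)-1-{5-[(4S,15S)-4,15-bis(benzyloxy)hexadecyl]furan-2-yl}ethyl]carbamate | C[C@H](OCc1ccccc1)CCCCCCCCCC[C@H](OCc1ccccc1)CCCc1ccc(o1)[C@@H](C)NC(=O)OCc1ccccc1 | intermediate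
18 | benzyl N-[(2R,4Z,10S,21S)-10,21-bis(benzyloxy)-3,6-dioxodocos-4-en-2-yl]carbamate | C[C@H](OCc1ccccc1)CCCCCCCCCC[C@H](OCc1ccccc1)CCCC(=O)/C=C\C(=O)[C@@H](C)NC(=O)OCc1ccccc1 | intermediate
19 | benzyl (2R)-6-[(4S,15S)-4,15-bis(benzyloxy)hexadecyl]-6-hydroxy-2-methyl-3-oxo-3,6-dihydropyridine-1(2H)-carboxylate (both C6 epimers) | C[C@H](OCc1ccccc1)CCCCCCCCCC[C@H](OCc1ccccc1)CCCC1(O)C=CC(=O)[C@@H](C)N1C(=O)OCc1ccccc1 | intermediate
20 | benzyl N-[(2R,10S,21S)-10,21-bis(benzyloxy)-3,6-dioxodocosan-2-yl]carbamate | C[C@H](OCc1ccccc1)CCCCCCCCCC[C@H](OCc1ccccc1)CCCC(=O)CCC(=O)[C@@H](C)NC(=O)OCc1ccccc1 | intermediate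
21 | benzyl N-[(2R,3S,10S,21S)-10,21-bis(benzyloxy)-3-hydroxy-6-oxodocosan-2-yl]carbamate | C[C@H](OCc1ccccc1)CCCCCCCCCC[C@H](OCc1ccccc1)CCCC(=O)CC[C@H](O)[C@@H](C)NC(=O)OCc1ccccc1 | intermediate
22 | (2R,3S,10S,21S)-2-amino-10,21-bis(benzyloxy)-3-hydroxydocosan-6-one | C[C@H](OCc1ccccc1)CCCCCCCCCC[C@H](OCc1ccccc1)CCCC(=O)CC[C@H](O)[C@@H](C)N | intermediate
23 | (2R,3S)-6-[(4S,15S)-4,15-bis(benzyloxy)hexadecyl]-2-methyl-2,3,4,5-tetrahydropyridin-3-ol | C[C@H](OCc1ccccc1)CCCCCCCCCC[C@H](OCc1ccccc1)CCCC1=N[C@H](C)[C@@H](O)CC1 | intermediate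
24 | (2R,3S,6S)-6-[(4S,15S)-4,15-bis(benzyloxy)hexadecyl]-2-methylpiperidin-3-ol | C[C@H](OCc1ccccc1)CCCCCCCCCC[C@H](OCc1ccccc1)CCC[C@H]1CC[C@H](O)[C@@H](C)N1 | intermediate
25 | (2R,3S,6S)-6-[(4S,15S)-4,15-dihydroxyhexadecyl]-2-methylpiperidin-3-ol | C[C@H](O)CCCCCCCCCC[C@H](O)CCC[C@H]1CC[C@H](O)[C@@H](C)N1 | target

**Step count**
Total steps: 12. Longest linear sequence: 10 steps (steps 1–5 and 8–12).

**Steps most likely to fail**

Step 11. The hydride may also reduce the unactivated C6 ketone, or chelation may be incomplete so that the anti preference erodes. The fallback sets out from hemiaminal 19 and returns at cyclic imine 23; it keeps the ring closed and sets C3 under cyclic control.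
- The hemiaminal is locked with MeOH and pyridinium p-toluenesulfonate as benzyl (2R)-6-[(4S,15S)-4,15-bis(benzyloxy)hexadecyl]-6-methoxy-2-methyl-3-oxo-3,6-dihydropyridine-1(2H)-carboxylate F1.
- The ring alkene is hydrogenated over Pd/C–ethylenediamine, which spares the carbamate and the benzyl ethers, to benzyl (2R)-6-[(4S,15S)-4,15-bis(benzyloxy)hexadecyl]-6-methoxy-2-methyl-3-oxopiperidine-1-carboxylate F2.
- NaBH4 reduces the only ketone from the face opposite the pseudoaxial C2 methyl to the 2,3-cis alcohol benzyl (2R,3R)-6-[(4S,15S)-4,15-bis(benzyloxy)hexadecyl]-3-hydroxy-6-methoxy-2-methylpiperidine-1-carboxylate F3.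
- Mitsunobu inversion with 4-nitrobenzoic acid, PPh3 and diisopropyl azodicarboxylate should give benzyl (2R,3S)-6-[(4S,15S)-4,15-bis(benzyloxy)hexadecyl]-6-methoxy-2-methyl-3-[(4-nitrobenzoyl)oxy]piperidine-1-carboxylate F4.
- K2CO3 in MeOH gives benzyl (2R,3S)-6-[(4S,15S)-4,15-bis(benzyloxy)hexadecyl]-3-hydroxy-6-methoxy-2-methylpiperidine-1-carboxylate F5.
- Under the conditions of step 12 the carbamate is cleaved, the N–H ketal loses methanol to give 23, and the route continues to 25.

Step 9. The peracid may over-oxidise the product, or the carbamate nitrogen may close only partly onto the ketone so that the tertiary hemiaminal decomposes on isolation. The fallback sets out from furan 17 and returns at diketone 20. NBS with NaHCO3 in aqueous acetone at −20 °C, followed by pyridine, opens the furan to the open-chain enedione benzyl N-[(2R,4E,10S,21S)-10,21-bis(benzyloxy)-3,6-dioxodocos-4-en-2-yl]carbamate F6, whose trans geometry keeps nitrogen away from C6. Zn/AcOH as in step 10 then gives 20.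

Step 12. The free C3 hydroxyl may hold the C6 carbonyl as the lactol, so that imine formation is slow and the amino ketone is diverted, or the product amine may slow debenzylation. The fallback sets out from 21 and returns at 25. Silylation with TBSOTf and 2,6-lutidine gives benzyl N-[(2R,3S,10S,21S)-10,21-bis(benzyloxy)-3-(tert-butyldimethylsilyloxy)-6-oxodocosan-2-yl]carbamate F7, in which the ketone is free. Hydrogenation as in step 12 gives (2R,3S,6S)-3-(tert-butyldimethylsilyloxy)-6-[(4S,15S)-4,15-dihydroxyhexadecyl]-2-methylpiperidine F8. HCl in MeOH then removes the silyl group to give 25.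

Further compounds
F1 | step 11 | benzyl (2R)-6-[(4S,15S)-4,15-bis(benzyloxy)hexadecyl]-6-methoxy-2-methyl-3-oxo-3,6-dihydropyridine-1(2H)-carboxylate | C[C@H](OCc1ccccc1)CCCCCCCCCC[C@H](OCc1ccccc1)CCCC1(OC)C=CC(=O)[C@@H](C)N1C(=O)OCc1ccccc1
F2 | step 11 | benzyl (2R)-6-[(4S,15S)-4,15-bis(benzyloxy)hexadecyl]-6-methoxy-2-methyl-3-oxopiperidine-1-carboxylate | C[C@H](OCc1ccccc1)CCCCCCCCCC[C@H](OCc1ccccc1)CCCC1(OC)CCC(=O)[C@@H](C)N1C(=O)OCc1ccccc1
F3 | step 11 | benzyl (2R,3R)-6-[(4S,15S)-4,15-bis(benzyloxy)hexadecyl]-3-hydroxy-6-methoxy-2-methylpiperidine-1-carboxylate | C[C@H](OCc1ccccc1)CCCCCCCCCC[C@H](OCc1ccccc1)CCCC1(OC)CC[C@@H](O)[C@@H](C)N1C(=O)OCc1ccccc1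
F4 | step 11 | benzyl (2R,3S)-6-[(4S,15S)-4,15-bis(benzyloxy)hexadecyl]-6-methoxy-2-methyl-3-[(4-nitrobenzoyl)oxy]piperidine-1-carboxylate | C[C@H](OCc1ccccc1)CCCCCCCCCC[C@H](OCc1ccccc1)CCCC1(OC)CC[C@H](OC(=O)c2ccc(cc2)[N+](=O)[O-])[C@@H](C)N1C(=O)OCc1ccccc1
F5 | step 11 | benzyl (2R,3S)-6-[(4S,15S)-4,15-bis(benzyloxy)hexadecyl]-3-hydroxy-6-methoxy-2-methylpiperidine-1-carboxylate | C[C@H](OCc1ccccc1)CCCCCCCCCC[C@H](OCc1ccccc1)CCCC1(OC)CC[C@H](O)[C@@H](C)N1C(=O)OCc1ccccc1
F6 | step 9 | benzyl N-[(2R,4E,10S,21S)-10,21-bis(benzyloxy)-3,6-dioxodocos-4-en-2-yl]carbamate | C[C@H](OCc1ccccc1)CCCCCCCCCC[C@H](OCc1ccccc1)CCCC(=O)/C=C/C(=O)[C@@H](C)NC(=O)OCc1ccccc1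
F7 | step 12 | benzyl N-[(2R,3S,10S,21S)-10,21-bis(benzyloxy)-3-(tert-butyldimethylsilyloxy)-6-oxodocosan-2-yl]carbamate | C[C@H](OCc1ccccc1)CCCCCCCCCC[C@H](OCc1ccccc1)CCCC(=O)CC[C@H](O[Si](C)(C)C(C)(C)C)[C@@H](C)NC(=O)OCc1ccccc1
F8 | step 12 | (2R,3S,6S)-3-(tert-butyldimethylsilyloxy)-6-[(4S,15S)-4,15-dihydroxyhexadecyl]-2-methylpiperidine | C[C@H](O)CCCCCCCCCC[C@H](O)CCC[C@H]1CC[C@H](O[Si](C)(C)C(C)(C)C)[C@@H](C)N1
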